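The runs are simulated with constants of no real substance, noise included.

In a one-step world, where substrate meets free catalyst and leaves as product, your hunch holds: the rate follows the catalyst charged, and going from 1.7 mM to 15 mM gives a factor of 8.82. The scheme for this flask has more steps than that, and one of them turns free catalyst and impurity into spent catalyst.

| flask | substrate | partner | free catalyst | impurity | remark |
|---|---|---|---|---|---|
| birch | 19 mM | 95 mM | 1.7 mM | 0.66 mM | the very flask that is asked about, followed so far |
| alder | 19 mM | 140 mM | 1.7 mM | 0.66 mM | run made earlier |
| flask | 19 mM | 95.0 mM | 1.7 mM | 0.66 mM |  |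

- birch (time / s: product / %, substrate / %): 10.0: 0.6, 99.3; 15.0: 0.1, 99.5; 20.0: 1.1, 97.3; 25.0: 1.7, 96.4
- alder (time / s: product / %, substrate / %): 12.0: 0.3, 98.7; 25.0: 1.5, 96.0; 40.0: 4.1, 94.4; 50.0: 5.3, 94.1; 60.0: 7.1, 92.7; 80.0: 9.8, 89.8

(standard deviation of a reading: 0.5 percentage points)

* factor on the rate of making product when 50% of the substrate are converted if partner is charged twice over
* factor on the rate when 50% of the substrate are converted if free catalyst is charged at 15 mM instead

- what may be going on: partner + free catalyst -> catalyst intermediate A; catalyst intermediate A <-> catalyst intermediate B; substrate + catalyst intermediate B -> catalyst intermediate C; catalyst intermediate C -> catalyst intermediate D; catalyst intermediate D -> released group + catalyst intermediate E; catalyst intermediate E -> free catalyst + product; free catalyst + impurity -> spent catalyst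
- no earlier run changes the charge of free catalyst; that part of a forecast is a guess

So subtract before dividing. The charge of 1.7 mM less 0.66 mM of impurity leaves 1.04 mM. Call this the working catalyst, the catalyst charged minus the impurity charged, or the active-site concentration left after an irreversible inhibitor. At 15 mM it is 14.3 mM, and a rate proportional to it rises by 13.8, which is my number, though a guess, as no earlier run changes the catalyst charge.

On partner, birch shows 1.7% product at 25.0 s with 95 mM charged, and alder shows 1.5% at 25.0 s with 140 mM. That gap is smaller than the scatter of 0.5 percentage points, but alder holds only 1.47 times the partner of birch, so this one noisy pair of readings does not tell a weak dependence on partner from a proportional one.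

The forecast gives 1.1 for partner twice over, between 1 and 1.6, on the ground that “Doubling partner should then change little”. For the catalyst it gives 13.5, between 9 and 15, a little below my number.

    partner + free catalyst → catalyst intermediate A (k = 1.43 M⁻¹ s⁻¹)
    catalyst intermediate A ⇌ catalyst intermediate B (K = 0.390, k = 0.216 s⁻¹)
    substrate + catalyst intermediate B → catalyst intermediate C (k = 11.5 M⁻¹ s⁻¹)
    catalyst intermediate C → catalyst intermediate D (k = 0.255 s⁻¹)
    catalyst intermediate D → released group + catalyst intermediate E (k = 0.329 s⁻¹)
    catalyst intermediate E → free catalyst + product (k = 0.209 s⁻¹)
    free catalyst + impurity → spent catalyst (k = 5980 M⁻¹ s⁻¹)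

The flask gives 1.09 for partner twice over and 15.2 for the catalyst, above the 13.8 of working catalyst. At the start, free catalyst is used by partner at 0.034 of the rate at which impurity uses it. Working catalyst is 61.2% of the charge in this flask. At 2.00 min, spent catalyst holds 38.8%, and free catalyst with intermediates A to E adds up to 61.2%.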